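**Same road, slower clock.** If cooling a flask slows its steps alike, one run read at a stretched time stands for another.

| flask | starting material | coupling partner | protic impurity | temperature | remark | time |
|---|---|---|---|---|---|---|
| Monday's | 25 mM | 50 mM | 6.2 mM | −15 °C | run made earlier |  |
| Sunday's | 25 mM | 50 mM | 25 mM | −4 °C | run made earlier |  |
| Wednesday's | 50 mM | 50 mM | 12.5 mM | −15 °C | run made earlier |  |
| dawn | 25 mM | 50.0 mM | 12.5 mM | 0 °C |  | 10 min |
| autumn | 25 mM | 50.0 mM | 12.5 mM | −20 °C |  | 10 min |

- Monday's (time / min: target / %, starting material / %): 1.00: 3.3, 56.7; 3.00: 12.3, 22.3; 6.00: 27.6, 5.9; 8.00: 32.7, 3.4; 12.0: 41.3, 0.6; 15.0: 43.1, 0.6; 20.0: 45.3, 0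
- Sunday's (time / min: target / %, starting material / %): 0.500: 6.0, 30.7; 1.50: 17.6, 4.0; 3.00: 30.2, 0.7; 4.00: 32.4, 0; 6.00: 32.9, 0; 8.00: 32.4, 0; 10.0: 31.4, 0
- Wednesday's (time / min: target / %, starting material / %): 4.00: 15.4, 18.7; 8.00: 28.1, 7.4; 12.0: 33.6, 5.3; 15.0: 38.1, 1.4; 20.0: 39.7, 1.7

(readings scatter by 1 percentage point)

1. the best flask by amount of target, in percent of the starting material charged; "all alike" if 1.5 percentage points covers them all (dawn / autumn / all alike)
2. amount of target at the end, in percent of the starting material charged, dawn
3. amount of target at the end, in percent of the starting material charged, autumn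

**The late rise.** By 8.00 min Monday's flask holds hardly any starting material (3.4%), yet target still climbs, so an intermediate lies between them. Take the gap between target and its plateau reading. On Monday's run it closes at 0.287 /min, on Sunday's at 1.16 /min. Both are readings and carry the scatter. Their ratio, 4.03, is the clock lift: how much faster this late rise ran in Sunday's flask at −4 °C than in Monday's at −15 °C, two runs that also differ in impurity. I spread it evenly in logarithm per degree and use it to convert a flask's minutes for the late rise to minutes on Monday's clock. That is an assumption, and it says nothing of the fall of starting material.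

**Dawn, my reckoning.** Dawn's 10 min become 66.9 min on Monday's clock, beyond Monday's last reading at 20.0 min. So I expect a plateau. Wednesday's flask has dawn's impurity, though twice dawn's starting material, and its last reading is 39.7%. I take that.

**Autumn, two ways.** Autumn's 10 min become 5.31 min. Monday's curve, read there and scaled down by the ratio of the last readings, since Monday's flask has 6.2 mM impurity against 12.5 mM, gives 21.1%. Wednesday's curve, read directly, gives 19.5%. They come from different flasks but share the clock, so their agreement tests the curves and leaves the lift untested.

**The forecast.** It names dawn, with 38% there and 21% in autumn. Its ground for autumn: “Only about half is converted at 10 min”.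

**The result.** Dawn gives 40.9% and autumn 21.7%, so dawn is best. At 10.0 min autumn still holds 28.1% intermediate. Autumn's 100 min are 53.1 min on Monday's clock, past Monday's last reading, and the computed target there is 38.7%.

    starting material + target → side product B (k = 0.00669 /M/s, Ea = 44.0 kJ/mol)
    intermediate → side product A (k = 8.87 × 10⁻⁴ /s, Ea = 77.0 kJ/mol)
    starting material + protic impurity → quenched substrate (k = 0.227 /M/s, Ea = 44.0 kJ/mol)
    intermediate → target (k = 0.00110 /s, Ea = 76.0 kJ/mol)
    starting material + coupling partner → intermediate (k = 0.109 /M/s, Ea = 55.0 kJ/mol)
    (constants at −20 °C)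

**A colder dawn.** Repeat dawn at −25 °C. The lift turns its 10 min into 2.82 min, and Monday's scaled curve reads 10.1%. The computed flask gives 10.8% target.

The readings are calculated with constants of no real substance, noise included.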